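**Strategy.** The target is a linear trimer of gallic acid in which each ester oxygen sits on C4 of rings A and B, between hydroxyls on C3 and C5 that could compete as acyl acceptors. The plan removes that ambiguity by carrying the six C3/C5 oxygens of rings A, B and C as bromine: each 3,5-dibromo-4-hydroxybenzoyl unit then has a single phenol, so both depside esters form at C4 only. The precursor of the key step is the hexabromo tris(4-oxybenzoate) with a benzyl ester on ring A and a benzyl ether on O4 of ring C. One operation, sixfold borylation and oxidation, converts all six C–Br bonds into C–OH; hydrogenolysis finishes.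

Key step: step 6

Remark on the chemistry: the target has no stereocentre. Reagent 13 is counted as a starting material although none of its atoms remains in the target. A hydroxyl next to a depside ester can accept the acyl group under base (shift from O4 to O3), so from the key step onward the material is handled under neutral or slightly acidic conditions. Ring B is brought in as the commercial aldehyde 7, so its carboxyl group needs no protecting group.

Step 1
Reactants: 1 3,5-dibromo-4-hydroxybenzoic acid; 2 benzyl alcohol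
Product: 3 benzyl 3,5-dibromo-4-hydroxybenzoate
Conditions: BnOH (5 equiv), TsOH·H2O (cat.), toluene, reflux, Dean–Stark
Reagents that add atoms: benzyl alcohol 2, OCc1ccccc1
Why: Fischer esterification with azeotropic removal of water converts only the carboxyl group, since under acid the bromine-flanked phenol is neither alkylated nor acylated, and this gives the ring A unit with its single free hydroxyl on C4.

Step 2
Reactants: 1 3,5-dibromo-4-hydroxybenzoic acid; 4 benzyl bromide
Product: 6 4-benzyloxy-3,5-dibromobenzoic acid, via bis-benzylated ester 5 (not isolated)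
Conditions: BnBr (2.3 equiv), K2CO3, DMF, 60 °C; then aq. NaOH, MeOH, 60 °C; then aq. HCl to pH 2
Reagents that add atoms: benzyl bromide 4, BrCc1ccccc1; sodium hydroxide, [Na+].[OH-]
Why: Williamson alkylation of the phenoxide and the carboxylate followed by saponification of the benzyl ester in the same flask; the benzyl aryl ether is inert to hydroxide, and acid 6 is separated from neutral by-products by acid–base extraction.

Step 3
Reactants: 6 4-benzyloxy-3,5-dibromobenzoic acid; 7 3,5-dibromo-4-hydroxybenzaldehyde
Product: 9 2,6-dibromo-4-formylphenyl 4-benzyloxy-3,5-dibromobenzoate, via acid chloride 8 (not isolated)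
Conditions: (COCl)2, DMF (cat.), CH2Cl2, 0 °C to rt, evaporate; then 7, Et3N, DMAP (cat.), CH2Cl2, 0 °C to rt
Reagents that add atoms: oxalyl chloride, O=C(Cl)C(=O)Cl (chlorine of 8 only)
Why: Acid chloride formation through the chloroiminium salt from DMF, then nucleophilic acyl substitution by the phenoxide of 7 under acyl-transfer catalysis; 7 has one hydroxyl, so the ester can only form on C4 of the future ring B, and the aldehyde is inert here.

Step 4
Reactants: 9 2,6-dibromo-4-formylphenyl 4-benzyloxy-3,5-dibromobenzoate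
Product: 10 3,5-dibromo-4-(4-benzyloxy-3,5-dibromobenzoyl)oxybenzoic acid
Conditions: NaClO2, NaH2PO4, 2-methyl-2-butene, t-BuOH/THF/H2O, 0 °C to rt
Reagents that add atoms: sodium chlorite, [Na+].[O-]Cl=O
Why: Pinnick oxidation: chlorous acid adds to the aldehyde and the adduct fragments to the acid at about pH 4, where the aryl ester, the benzyl ether and the aryl bromides are inert, while 2-methyl-2-butene traps the hypochlorous acid.

Step 5
Reactants: 10 3,5-dibromo-4-(4-benzyloxy-3,5-dibromobenzoyl)oxybenzoic acid; 3 benzyl 3,5-dibromo-4-hydroxybenzoate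
Product: 12 benzyl 3,5-dibromo-4-[3,5-dibromo-4-(4-benzyloxy-3,5-dibromobenzoyl)oxybenzoyl]oxybenzoate, via acid chloride 11 (not isolated)
Conditions: (COCl)2, DMF (cat.), CH2Cl2, rt, evaporate; then slow addition of 3 and Et3N, CH2Cl2, 0 °C to rt
Reagents that add atoms: oxalyl chloride, O=C(Cl)C(=O)Cl (chlorine of 11 only)
Why: Nucleophilic acyl substitution of the acid chloride by the phenoxide of 3, whose only hydroxyl is on C4 of ring A; the acid chloride is far more electrophilic than the bromine-shielded aryl ester already present, and slow addition of phenol and amine without a nucleophilic catalyst should keep ester exchange down.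

Step 6
Reactants: 12 benzyl 3,5-dibromo-4-[3,5-dibromo-4-(4-benzyloxy-3,5-dibromobenzoyl)oxybenzoyl]oxybenzoate; 13 bis(pinacolato)diboron
Product: 15 benzyl 3,5-dihydroxy-4-[3,5-dihydroxy-4-(4-benzyloxy-3,5-dihydroxybenzoyl)oxybenzoyl]oxybenzoate, via hexakis(pinacolboronate) 14 (not isolated)
Conditions: Pd(dppf)Cl2 (5 mol% per Br), 13 (9 equiv), dry KOAc (18 equiv), 1,4-dioxane, 80 °C; filter through Celite under argon; then NMO (20 equiv), THF, rt to 40 °C; cold aq. citric acid work-up
Reagents that add atoms: bis(pinacolato)diboron 13, CC1(C)OB(OC1(C)C)B1OC(C)(C)C(C)(C)O1 (boryl groups of 14 only); N-methylmorpholine N-oxide, C[N+]1([O-])CCOCC1 (the six new oxygen atoms)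
Why: Zerovalent palladium formed from Pd(dppf)Cl2 adds oxidatively to each C–Br bond, bromide on the divalent arylpalladium is exchanged for acetate, the Pd–OAc species transmetalates with 13 and reductive elimination releases the arylboronate; the amine oxide oxygen then adds to boron and the aryl group shifts from boron to oxygen with loss of N-methylmorpholine, giving aryl borates that the acidic work-up hydrolyses to phenols. The closest known reaction types are the Miyaura borylation of aryl bromides and the amine-oxide oxidation of arylboronic esters to phenols, here applied six times in one molecule. No ring is closed and no stereocentre is formed. The step needs insertion into C–Br and not into the acyl C–O bonds of the aryl esters, which the bisphosphine palladium catalyst should secure, and complete sixfold conversion without hydrodebromination, which dry conditions, excess 13 and the unsubstituted position beside every bromine favour. The depside esters must not be exchanged or shifted: the only base is a carboxylate, which is filtered off before oxidation, the oxidant is neutral, and each new oxygen stays masked as a borate until the cold acidic work-up, so no phenoxide should stand next to an ester. O4 of every ring is still acylated or benzylated, so 15 has no free catechol and should tolerate air and chromatography.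

Step 7
Reactants: 15 benzyl 3,5-dihydroxy-4-[3,5-dihydroxy-4-(4-benzyloxy-3,5-dihydroxybenzoyl)oxybenzoyl]oxybenzoate
Product: 16 3,5-dihydroxy-4-[3,5-dihydroxy-4-(3,4,5-trihydroxybenzoyl)oxybenzoyl]oxybenzoic acid
Conditions: H2 (1 atm), 10% Pd/C, THF, rt; filter, evaporate below 30 °C
Reagents that add atoms: none
Why: Hydrogenolysis of the benzyl ester and the benzyl aryl ether on palladium under neutral conditions; aryl esters are not cleaved, and with no base present the C4 esters should not shift to the neighbouring hydroxyls.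

**Compound list**

1 | 3,5-dibromo-4-hydroxybenzoic acid | O=C(O)c1cc(Br)c(O)c(Br)c1 | starting material
2 | benzyl alcohol | OCc1ccccc1 | starting material
3 | benzyl 3,5-dibromo-4-hydroxybenzoate | O=C(OCc1ccccc1)c1cc(Br)c(O)c(Br)c1 | intermediate
4 | benzyl bromide | BrCc1ccccc1 | starting material
5 | benzyl 4-benzyloxy-3,5-dibromobenzoate | O=C(OCc1ccccc1)c1cc(Br)c(OCc2ccccc2)c(Br)c1 | intermediate
6 | 4-benzyloxy-3,5-dibromobenzoic acid | O=C(O)c1cc(Br)c(OCc2ccccc2)c(Br)c1 | intermediate
7 | 3,5-dibromo-4-hydroxybenzaldehyde | O=Cc1cc(Br)c(O)c(Br)c1 | starting material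
8 | 4-benzyloxy-3,5-dibromobenzoyl chloride | O=C(Cl)c1cc(Br)c(OCc2ccccc2)c(Br)c1 | intermediate
9 | 2,6-dibromo-4-formylphenyl 4-benzyloxy-3,5-dibromobenzoate | O=Cc1cc(Br)c(OC(=O)c2cc(Br)c(OCc3ccccc3)c(Br)c2)c(Br)c1 | intermediate
10 | 3,5-dibromo-4-(4-benzyloxy-3,5-dibromobenzoyl)oxybenzoic acid | O=C(O)c1cc(Br)c(OC(=O)c2cc(Br)c(OCc3ccccc3)c(Br)c2)c(Br)c1 | intermediate
11 | 3,5-dibromo-4-(4-benzyloxy-3,5-dibromobenzoyl)oxybenzoyl chloride | O=C(Cl)c1cc(Br)c(OC(=O)c2cc(Br)c(OCc3ccccc3)c(Br)c2)c(Br)c1 | intermediate
12 | benzyl 3,5-dibromo-4-[3,5-dibromo-4-(4-benzyloxy-3,5-dibromobenzoyl)oxybenzoyl]oxybenzoate | O=C(OCc1ccccc1)c1cc(Br)c(OC(=O)c2cc(Br)c(OC(=O)c3cc(Br)c(OCc4ccccc4)c(Br)c3)c(Br)c2)c(Br)c1 | intermediate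
13 | bis(pinacolato)diboron | CC1(C)OB(OC1(C)C)B1OC(C)(C)C(C)(C)O1 | starting material
14 | benzyl 4-[4-[4-benzyloxy-3,5-bis(pinacolboryl)benzoyl]oxy-3,5-bis(pinacolboryl)benzoyl]oxy-3,5-bis(pinacolboryl)benzoate (pinacolboryl = 4,4,5,5-tetramethyl-1,3,2-dioxaborolan-2-yl) | O=C(OCc1ccccc1)c1cc(B5OC(C)(C)C(C)(C)O5)c(OC(=O)c2cc(B6OC(C)(C)C(C)(C)O6)c(OC(=O)c3cc(B7OC(C)(C)C(C)(C)O7)c(OCc4ccccc4)c(B8OC(C)(C)C(C)(C)O8)c3)c(B9OC(C)(C)C(C)(C)O9)c2)c(B5OC(C)(C)C(C)(C)O5)c1 | intermediate
15 | benzyl 3,5-dihydroxy-4-[3,5-dihydroxy-4-(4-benzyloxy-3,5-dihydroxybenzoyl)oxybenzoyl]oxybenzoate | O=C(OCc1ccccc1)c1cc(O)c(OC(=O)c2cc(O)c(OC(=O)c3cc(O)c(OCc4ccccc4)c(O)c3)c(O)c2)c(O)c1 | intermediate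
16 | 3,5-dihydroxy-4-[3,5-dihydroxy-4-(3,4,5-trihydroxybenzoyl)oxybenzoyl]oxybenzoic acid | O=C(O)c1cc(O)c(OC(=O)c2cc(O)c(OC(=O)c3cc(O)c(O)c(O)c3)c(O)c2)c(O)c1 | target

**Total step count:** 7

**Longest linear sequence:** 6 steps (steps 2 to 7, from 1 through 6, 9, 10, 12 and 15 to 16); step 1 is a one-step side branch.

**Steps most likely to fail**

Step 6. Several processes could spoil it:
- incomplete sixfold borylation with hydrodebromination at some sites, giving deoxy congeners that would be hard to separate;
- acyl exchange at the activated aryl esters by acetate at 80 °C;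
- cross-coupling between boronate and bromide sites of different molecules;
- shift of an acyl group from O4 to a new neighbouring hydroxyl once the borates are hydrolysed.

The fallback sets out from 3 and comes back at 16. It moves the C–Br to C–OH conversion to the monomer, where only two bromines and no depside ester are present, and carries the new hydroxyls as benzyl ethers, so each ring still offers one free hydroxyl when the esters are made. Phenol 3 would be protected with chloromethyl methyl ether and i-Pr2NEt in CH2Cl2 to give benzyl 3,5-dibromo-4-(methoxymethoxy)benzoate F1. Twofold Miyaura borylation (Pd(dppf)Cl2, 13, KOAc, 1,4-dioxane, 80 °C) would give benzyl 4-(methoxymethoxy)-3,5-bis(pinacolboryl)benzoate F2, oxidised without isolation by NMO to benzyl 3,5-dihydroxy-4-(methoxymethoxy)benzoate F3. Benzylation with 4 and K2CO3 in DMF would give benzyl 3,5-bis(benzyloxy)-4-(methoxymethoxy)benzoate F4. One part of F4 would be treated with CF3CO2H in wet CH2Cl2 at 0 °C to give benzyl 3,5-bis(benzyloxy)-4-hydroxybenzoate F5 (ring A unit); the other part would be saponified (LiOH, THF/MeOH/H2O) to 3,5-bis(benzyloxy)-4-(methoxymethoxy)benzoic acid F6 (ring B unit). Carbodiimide coupling of F6 with F5 (EDC·HCl, DMAP, CH2Cl2) should give benzyl 3,5-bis(benzyloxy)-4-[3,5-bis(benzyloxy)-4-(methoxymethoxy)benzoyl]oxybenzoate F7, and CF3CO2H in wet CH2Cl2 would free the ring B phenol to give benzyl 3,5-bis(benzyloxy)-4-[3,5-bis(benzyloxy)-4-hydroxybenzoyl]oxybenzoate F8. Commercial 3,4,5-tris(benzyloxy)benzoic acid would be converted with (COCl)2 and catalytic DMF into 3,4,5-tris(benzyloxy)benzoyl chloride F9, which should acylate F8 (Et3N, DMAP, CH2Cl2) to benzyl 3,5-bis(benzyloxy)-4-[3,5-bis(benzyloxy)-4-[3,4,5-tris(benzyloxy)benzoyl]oxybenzoyl]oxybenzoate F10. Hydrogenolysis of F10 (H2, 10% Pd/C, THF) should give 16.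

Step 5. The phenoxide of 3 could attack the ester already present in 11 or 12 instead of the acid chloride, scrambling the ring order and forming oligomers, and the acid chloride could hydrolyse before it reacts. The fallback sets out from 7 and comes back at 12. It reverses the order of the two ester formations, so the first ester is made when no other activated ester exists and the last one uses the simple acid chloride 8 in excess. Aldehyde 7 would be protected (chloromethyl methyl ether, i-Pr2NEt, CH2Cl2) as 3,5-dibromo-4-(methoxymethoxy)benzaldehyde F11 and oxidised under the conditions of step 4 to 3,5-dibromo-4-(methoxymethoxy)benzoic acid F12. Carbodiimide coupling with 3 (EDC·HCl, catalytic DMAP, CH2Cl2) should give benzyl 3,5-dibromo-4-[3,5-dibromo-4-(methoxymethoxy)benzoyl]oxybenzoate F13. CF3CO2H in wet CH2Cl2 at 0 °C would free the phenol to give benzyl 3,5-dibromo-4-(3,5-dibromo-4-hydroxybenzoyl)oxybenzoate F14. Acylation of F14 with an excess of 8 (Et3N, CH2Cl2, 0 °C) should give 12.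

Step 7. The free polyphenol could suffer acyl shift from O4 to O3 on prolonged contact with the catalyst or during concentration, the new trihydroxyphenyl ring C could autoxidise, and hydrogenolysis of the ring C ether could stall. The fallback sets out from 15 and comes back at 16 and makes no new compound (F0). It replaces the reductive cleavage by a Lewis-acid debenzylation: BCl3 with pentamethylbenzene as benzyl-cation scavenger in CH2Cl2 at −78 °C to 0 °C, quenched into cold aqueous THF. This removes the benzyl ether and the benzyl ester under acidic conditions, in which the phenols stay protonated and acyl shift should be slow.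

**Further compounds**

F1 | step 6 | benzyl 3,5-dibromo-4-(methoxymethoxy)benzoate | COCOc1c(Br)cc(cc1Br)C(=O)OCc1ccccc1
F2 | step 6 | benzyl 4-(methoxymethoxy)-3,5-bis(pinacolboryl)benzoate | COCOc1c(B2OC(C)(C)C(C)(C)O2)cc(cc1B3OC(C)(C)C(C)(C)O3)C(=O)OCc4ccccc4
F3 | step 6 | benzyl 3,5-dihydroxy-4-(methoxymethoxy)benzoate | COCOc1c(O)cc(cc1O)C(=O)OCc2ccccc2
F4 | step 6 | benzyl 3,5-bis(benzyloxy)-4-(methoxymethoxy)benzoate | COCOc1c(OCc2ccccc2)cc(cc1OCc3ccccc3)C(=O)OCc4ccccc4
F5 | step 6 | benzyl 3,5-bis(benzyloxy)-4-hydroxybenzoate | Oc1c(OCc2ccccc2)cc(cc1OCc3ccccc3)C(=O)OCc4ccccc4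
F6 | step 6 | 3,5-bis(benzyloxy)-4-(methoxymethoxy)benzoic acid | COCOc1c(OCc2ccccc2)cc(cc1OCc3ccccc3)C(=O)O
F7 | step 6 | benzyl 3,5-bis(benzyloxy)-4-[3,5-bis(benzyloxy)-4-(methoxymethoxy)benzoyl]oxybenzoate | COCOc1c(OCc2ccccc2)cc(cc1OCc3ccccc3)C(=O)Oc4c(OCc5ccccc5)cc(cc4OCc6ccccc6)C(=O)OCc7ccccc7
F8 | step 6 | benzyl 3,5-bis(benzyloxy)-4-[3,5-bis(benzyloxy)-4-hydroxybenzoyl]oxybenzoate | Oc1c(OCc2ccccc2)cc(cc1OCc3ccccc3)C(=O)Oc4c(OCc5ccccc5)cc(cc4OCc6ccccc6)C(=O)OCc7ccccc7
F9 | step 6 | 3,4,5-tris(benzyloxy)benzoyl chloride | O=C(Cl)c1cc(OCc2ccccc2)c(OCc3ccccc3)c(OCc4ccccc4)c1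
F10 | step 6 | benzyl 3,5-bis(benzyloxy)-4-[3,5-bis(benzyloxy)-4-[3,4,5-tris(benzyloxy)benzoyl]oxybenzoyl]oxybenzoate | O=C(OCc1ccccc1)c1cc(OCc2ccccc2)c(OC(=O)c2cc(OCc3ccccc3)c(OC(=O)c3cc(OCc4ccccc4)c(OCc4ccccc4)c(OCc4ccccc4)c3)c(OCc3ccccc3)c2)c(OCc2ccccc2)c1
F11 | step 5 | 3,5-dibromo-4-(methoxymethoxy)benzaldehyde | COCOc1c(Br)cc(C=O)cc1Br
F12 | step 5 | 3,5-dibromo-4-(methoxymethoxy)benzoic acid | COCOc1c(Br)cc(cc1Br)C(=O)O
F13 | step 5 | benzyl 3,5-dibromo-4-[3,5-dibromo-4-(methoxymethoxy)benzoyl]oxybenzoate | COCOc1c(Br)cc(cc1Br)C(=O)Oc1c(Br)cc(cc1Br)C(=O)OCc1ccccc1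
F14 | step 5 | benzyl 3,5-dibromo-4-(3,5-dibromo-4-hydroxybenzoyl)oxybenzoate | Oc1c(Br)cc(cc1Br)C(=O)Oc1c(Br)cc(cc1Br)C(=O)OCc1ccccc1
F0 | step 7 | none | none
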